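Late in the dusk flask the links still creep up while the first end groups hover near 2.13%, so something you cannot see keeps feeding them. At 0.833 d that unseen part is already 53.3% of the charge.

common to all: first end groups 0.10 M

| charge | second end groups | remark | time |
|---|---|---|---|
| dusk | 1 equiv | the very flask that is asked about, followed so far |  |
| flask | 1.00 equiv |  | 8.0 d |

dusk run (percent of the first end groups charged)

| time / d | links / % | first end groups / % |
|---|---|---|
| 0.833 | 41.0 | 5.7 |
| 1.67 | 44.0 | 3.0 |
| 2.50 | 46.2 | 2.6 |
| 3.00 | 48.2 | 2.7 |
| 4.00 | 50.2 | 1.8 |
| 5.00 | 52.0 | 1.9 |

(standard deviation of a reading: 0.3 percentage points)

- oak: at 8.0 d add second end groups, 50.0% of the amount charged, then wait 15 d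
- cedar: at 8.0 d take out 90% of the links then present, then wait 15 d
- maple: at 8.0 d add first end groups, 50.0% of the amount charged, then wait 15 d
- birch: change nothing and wait 15 d more

- links taken out counts as made
- additions bring no volume worth counting

1. links, in percent of the first end groups first charged, at 8.0 d
2. which option adds most links ("none" when 2 percentage points or less is all one gets) (oak / cedar / maple / birch / none)
3. links present, with what was taken out counted in, in percent of the first end groups first charged, after oak
4. links present, with what was taken out counted in, in percent of the first end groups first charged, after maple

Treat the free first end groups as a small tank with a drain. Between 3.00 d and 5.00 d links rise at 0.0190 d⁻¹, as a fraction of the charge, and dividing by the tank's content gives 0.891 d⁻¹. Call this the pull, the chance per day that a free first end group becomes a link: a pseudo-first-order rate constant, with a time constant of 1.12 d. Is it only noise? The two link readings differ by 3.8 percentage points against a scatter of 0.3 points, so it is rough but real.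

Run the slope straight on and links reach 57.7% at 8.0 d. But the slope read 0.0265 d⁻¹ earlier, so it seems to be falling, and I take 57.7% as my high estimate.

Now the options. A link needs both partners, so the pull should follow [second end groups], which stand near 42.3% if links are what used them. Oak adds 50.0% of their charge, which makes the pull after oak about twice that after maple. The objection is that maple adds just as much to the unseen store behind the tank, so if [first end groups] follow that store, the product [first end groups][second end groups] gains equally, a tie if links are the one exit. Yet a second exit may hide in the unseen part, which the readings do not show. A loss that ignores [second end groups] takes a smaller share where the pull is larger, so I commit to oak, then maple.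

The forecast says 57.3%, 80% after oak, 87% after maple, and picks maple, “Maple wins, but the dormant form's nature is assumed”.

The flask gives 56.5%, and oak wins with 74.1% against 68.2% after maple. At 8.00 d this flask has 28% of its second end groups free, and rings, which the readings did not show, hold 15.6%.

    first end groups + second end groups → links (k = 0.988 L mol⁻¹ h⁻¹)
    first end groups + second end groups → rings, rate k2*[first end groups] as long as [second end groups] is above zero (k = 0.0159 h⁻¹)
    first end groups ⇌ dormant form (K = 9.60, k = 0.0906 h⁻¹)

The pull was read with 37.6% of the second end groups free at 4.00 d; scaled to the moment just after the addition at 8.0 d, it is 1.84 d⁻¹ for oak and 0.661 d⁻¹ for maple, and against the ring step's 0.382 d⁻¹ the chance that a free first end group becomes a link at that moment is 82.8% and 63.4%. In a neighbour flask with 0.25 M of first end groups, the same scaling gives 0.977 d⁻¹ at 8.00 d, a chance of 71.9% at that late moment, and that flask has gathered over its whole run 73.6% links against 9.87% rings.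

(The runs are simulated with constants of no real substance, noise included.)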